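**Remark on the chemistry (assumption):** the target is taken as the achiral 3,3'-bicoumarin of the given SMILES. Unprimed locants belong to the 7-hydroxy-6,8-dimethoxycoumarin unit (benzene ring A, pyranone ring B), primed locants to the 6,7-dihydroxycoumarin unit (pyranone ring C, benzene ring D). Compounds 1, 5 and 7 are taken as commercial.

## Analysis of the target

Arteminorin C is an unsymmetrical 3,3'-bicoumarin, C20H14O9: a 7-hydroxy-6,8-dimethoxycoumarin unit (rings A and B) is joined through the C3–C3' bond to a 6,7-dihydroxycoumarin unit (rings C and D). There is no stereocenter, and the C3–C3' axis is flanked only by H-4, H-4' and the two lactone carbonyl groups, so it rotates freely and no axial chirality has to be controlled. The feature the strategy is built on is the chain C2–C3–C3'–C2': four contiguous carbons with a carboxyl-level carbon at each end, a succinic acid unit buried in rings B and C, whose inner carbons C3 and C3' each carry one methine carbon (C4, C4') at the aldehyde oxidation level, placed ortho to a ring oxygen (O1, O1') on rings A and D. Rings B and C are therefore, formally, two different salicylaldehydes condensed on the two ends of one succinate, and the central bond need not be made at all. Sensitive groups are the catechol of ring D (air oxidation in base), three free phenols, two lactones that open reversibly in aqueous base, and two aryl methyl ethers that must survive the unmasking of the three hydroxyl groups, which rules out a final global demethylation. The main difficulty is the lack of symmetry: the two arenes must be placed on the two ends of the four-carbon chain without statistical mixtures, and a coupling at C3–C3' would have to join two electron-poor, alpha-carbonyl sp2 carbons. A second difficulty is ring A, whose 6,7,8-trioxygenation needs a salicylaldehyde with the free hydroxyl wedged between the formyl group and a methoxy group, and with O7 distinguished from O6 and O8.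

## Retrosynthetic reasoning

**13 to 12.** The three hydroxyl groups (O7, O6', O7') are masked by acid-labile acetals only: a methoxymethyl ether on ring A and a diphenylmethylene ketal bridging the catechol of ring D. Both survive base, and both fall in one acidic operation that touches neither the methyl ethers nor the lactones. Hydrogenolytic groups were avoided because the two C3=C4 double bonds are reducible.

**12 to 10 (key disconnection).** Both C3=C4 and C3'=C4' are cut, which opens rings B and C at once and reveals the mixed bis(2-formylaryl) succinate 10. The cut is made here because it leaves C3–C3' untouched: that bond is the C2–C3 bond of succinic anhydride 7 and is bought, not made. Each cut is the retron of an intramolecular aldol condensation of a 2-formylaryl ester. The pairing of the two different arenes is written into the diester before any ring exists, so no cross-coupling and no coumarin functionalisation is needed. The forward reaction has to enolise two ester methylene groups, close two six-membered rings through the monocyclised ester 11 with twofold dehydration, and keep each aryloxy group on its own carbonyl carbon.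

**10 to 8 and 4.** The O1–C2 ester bond on the ring A side is cut. The acid 8 is activated as the acyl chloride 9 and met by the hindered phenol 4, so the second arene is introduced by a reaction that cannot touch the first ester.

**8 to 6 and 7.** The O1'–C2' ester bond is cut. Opening the cyclic anhydride 7 with phenol 6 acylates once and only once, so the anhydride itself desymmetrises the four-carbon unit.

**6 to 5.** Only O4 and O5 of 5 are ortho to each other, so a cyclic ketal can form only there and leaves the hydroxyl next to the formyl group free without any selectivity problem.

**4 to 3 to 2 to 1.** The ring A salicylaldehyde is traced to syringaldehyde 1, which already holds the formyl group and the O6/O7/O8 pattern. The missing hydroxyl ortho to the formyl group is introduced through bromide 2 and copper-mediated hydroxylation to 3. The more acidic hydroxyl para to the formyl group is then capped selectively to give 4.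

## Alternatives that were turned down

**Alternative 1:** (the textbook route) Disconnection of C3–C3' by Suzuki–Miyaura coupling. The forward key step joins the 3-bromocoumarin A1 and the coumarin-3-boronate A2 with a zerovalent palladium catalyst such as Pd(PPh3)4 and aqueous base. It was turned down for these reasons:
- Rings B and C must first be built separately on 4 and 6, and each coumarin then needs functionalisation at C3.
- Bromination has to discriminate C3 from the free positions of the electron-rich rings A and D.
- A boronate on the carbon alpha to a lactone carbonyl is prone to protodeboronation, and the aqueous base that the coupling needs also opens lactones.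
- The route costs about four more steps and makes the hardest bond last instead of buying it.

**Alternative 2:** Disconnection of the two lactone C–O bonds (O1–C2, O1'–C2') after two successive Stobbe condensations of a succinic diester with O-protected forms of 4 and 6, leading to the bis(arylidene)succinate A3. The forward key step is photochemical E-to-Z isomerisation of both alkenes of A3 with double lactonisation. It was turned down for these reasons:
- Stobbe condensation places each aryl group trans to its ester carbonyl, so both alkenes have the wrong geometry for lactonisation and light is required.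
- Under irradiation the aryl–C=C–C=C hexatriene of a bis(arylidene)succinate is set up for six-electron electrocyclisation to a 1-aryl-1,2-dihydronaphthalene, which would divert material to a different skeleton.
- Two Stobbe steps, re-esterification and protection and release of the two ortho hydroxyl groups make the route longer than the one chosen.

**Alternative 3:** Disconnection of both carbonyl carbons (C2–C3, C2–O1, C2'–C3', C2'–O1'), leading to the diene A4. The forward key step is a double phenol-directed alkenyl C–H cyclocarbonylation of A4 with Pd(OAc)2 (divalent palladium), Cu(OAc)2 as reoxidant and CO. It was turned down for these reasons: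
- The reaction type is established for 2-vinylphenols with terminal or 1,1-disubstituted alkenes, not for the two internal C–H bonds of a conjugated diene.
- After the first carbonylation the second C–H bond is part of an electron-poor dienoate and should be much less reactive.
- The electron-rich, hydroquinone-like phenols of A4 are exposed to an oxidant.
- A4 itself needs four to five steps of olefination chemistry, so the key step would not repay its precursor.

Key step: step 7

## Route

Step 1
Reactants: 1 syringaldehyde (4-hydroxy-3,5-dimethoxybenzaldehyde)
Product: 2 2-bromo-4-hydroxy-3,5-dimethoxybenzaldehyde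
Conditions: Br2 (1.05 equiv), AcOH, rt
Reagents that add atoms: bromine, BrBr
Why: Electrophilic aromatic bromination; the two free positions are equivalent, each ortho to one methoxy group and para to the other, so one monobromide should form, and the first bromine deactivates the ring against a second.

Step 2
Reactants: 2 2-bromo-4-hydroxy-3,5-dimethoxybenzaldehyde
Product: 3 2,4-dihydroxy-3,5-dimethoxybenzaldehyde
Conditions: NaOH (4 M aq), CuSO4·5H2O (10 mol%), reflux, N2; then HCl (aq)
Reagents that add atoms: sodium hydroxide, [Na+].[OH-]
Why: Copper-catalysed Ullmann-type hydroxylation of an aryl bromide activated by the ortho formyl group; the para phenoxide turns the aldehyde into a vinylogous carboxylate and so should protect it from Cannizzaro disproportionation.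

Step 3
Reactants: 3 2,4-dihydroxy-3,5-dimethoxybenzaldehyde
Product: 4 2-hydroxy-3,5-dimethoxy-4-(methoxymethoxy)benzaldehyde
Conditions: MOMCl (1.05 equiv), K2CO3 (1.1 equiv), acetone, 0 °C to rt
Reagents that add atoms: chloromethyl methyl ether (MOMCl), COCCl
Why: Williamson-type O-alkylation; the hydroxyl para to the formyl group is the more acidic and is alkylated first, while the ortho hydroxyl is held in a hydrogen bond to the aldehyde, the usual basis of 4-selective alkylation of 2,4-dihydroxybenzaldehydes.

Step 4
Reactants: 5 2,4,5-trihydroxybenzaldehyde
Product: 6 6-hydroxy-2,2-diphenyl-1,3-benzodioxole-5-carbaldehyde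
Conditions: Ph2CCl2 (1.2 equiv), Ph2O, 175 °C, N2
Reagents that add atoms: dichlorodiphenylmethane, ClC(Cl)(c1ccccc1)c1ccccc1
Why: Twofold nucleophilic substitution that forms the cyclic diphenylmethylene ketal of a catechol; only O4 and O5 are ortho to each other, so the five-membered ring can close only there and the hydroxyl next to the formyl group stays free.

Step 5
Reactants: 6 6-hydroxy-2,2-diphenyl-1,3-benzodioxole-5-carbaldehyde; 7 succinic anhydride
Product: 8 4-[(6-formyl-2,2-diphenyl-1,3-benzodioxol-5-yl)oxy]-4-oxobutanoic acid
Conditions: Et3N (1.5 equiv), DMAP (10 mol%), CH2Cl2, rt; cold 1 M HCl wash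
Reagents that add atoms: none
Why: Nucleophile-catalysed ring opening of a cyclic anhydride by a phenol, which acylates exactly once; the cold acidic work-up keeps the product as the free acid, whose carboxylate could otherwise close back to the anhydride.

Step 6
Reactants: 8 4-[(6-formyl-2,2-diphenyl-1,3-benzodioxol-5-yl)oxy]-4-oxobutanoic acid; 4 2-hydroxy-3,5-dimethoxy-4-(methoxymethoxy)benzaldehyde
Product: 10 1-(6-formyl-2,2-diphenyl-1,3-benzodioxol-5-yl) 4-[6-formyl-2,4-dimethoxy-3-(methoxymethoxy)phenyl] butanedioate, via acyl chloride 9 (not isolated)
Conditions: (COCl)2 (1.2 equiv), DMF (cat.), CH2Cl2, 0 °C to rt, evaporate; then 4, pyridine (3 equiv), DMAP (5 mol%), CH2Cl2, 0 °C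
Reagents that add atoms: none
Why: Acyl chloride formation under acidic conditions keeps the carboxyl group protonated, and esterification of the hindered phenol 4 then proceeds through an acylpyridinium ion; the acid-labile methoxymethyl ether meets the mixture only after hydrogen chloride has been evaporated and pyridine is present.

Step 7
Reactants: 10 1-(6-formyl-2,2-diphenyl-1,3-benzodioxol-5-yl) 4-[6-formyl-2,4-dimethoxy-3-(methoxymethoxy)phenyl] butanedioate
Product: 12 7-[6,8-dimethoxy-7-(methoxymethoxy)-2-oxo-2H-chromen-3-yl]-2,2-diphenyl-6H-[1,3]dioxolo[4,5-g]chromen-6-one, via monocoumarin aryl ester 11 (not isolated)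
Conditions: DBU (3 equiv), 4 Å MS, MeCN (0.02 M), 60 °C
Reagents that add atoms: none
Why: DBU reversibly enolises one succinate methylene of 10 and the ester enolate adds to the formyl group on its own aryl ring, after which E1cB loss of hydroxide from the aldol adduct gives the first pyranone and leaves 11. In 11 the remaining methylene lies between an aryl ester and C3 of the new coumarin, so it is far more acidic than the first one and the second aldol condensation onto the second formyl group should follow quickly to give 12, with water as the only coproduct. The closest known reaction type is the intramolecular aldol condensation of 2-formylaryl esters, the ring-closing event of the Perkin coumarin synthesis, which is established for alkanoates, for succinic acid derivatives and for arylacetates (3-arylcoumarins). Ring B closes by formation of C3–C4 and ring C by formation of C3'–C4', each as a 6-(enolendo)-exo-trig aldol addition. No stereocenter is created: the transient carbinol centres are erased by dehydration, and the ring fixes the geometry of each new C3=C4 double bond. The step needs each enolate to take the aldehyde of its own ring (six-membered closure) and not that of the other ring (seven-membered closure), which is secured by ring size and by the reversibility of the aldol addition set against the irreversible dehydration to an aromatic-stabilised coumarin. It also needs the two aryloxy groups to stay on their carbonyl carbons, which high dilution, molecular sieves and a non-hydroxylic medium are meant to secure. The order of the two closures is immaterial, because both orders converge on 12.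

Step 8
Reactants: 12 7-[6,8-dimethoxy-7-(methoxymethoxy)-2-oxo-2H-chromen-3-yl]-2,2-diphenyl-6H-[1,3]dioxolo[4,5-g]chromen-6-one
Product: 13 arteminorin C (6,7-dihydroxy-3-(7-hydroxy-6,8-dimethoxy-2-oxo-2H-chromen-3-yl)-2H-chromen-2-one)
Conditions: conc. HCl (aq), MeOH/THF (1:1), 60 °C, N2
Reagents that add atoms: none
Why: Acid-catalysed acetal cleavage: methanolysis of the methoxymethyl ether and hydrolysis of the diphenylmethylene ketal through its diaryl-stabilised oxocarbenium ion; aryl methyl ethers and both lactones are inert to methanolic acid, and methanol carries the formaldehyde unit away as its dimethyl acetal.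

## Compound list

1 | syringaldehyde (4-hydroxy-3,5-dimethoxybenzaldehyde) | COc1cc(C=O)cc(OC)c1O | starting material
2 | 2-bromo-4-hydroxy-3,5-dimethoxybenzaldehyde | COc1cc(C=O)c(Br)c(OC)c1O | intermediate
3 | 2,4-dihydroxy-3,5-dimethoxybenzaldehyde | COc1cc(C=O)c(O)c(OC)c1O | intermediate
4 | 2-hydroxy-3,5-dimethoxy-4-(methoxymethoxy)benzaldehyde | COCOc1c(OC)cc(C=O)c(O)c1OC | intermediate
5 | 2,4,5-trihydroxybenzaldehyde | O=Cc1cc(O)c(O)cc1O | starting material
6 | 6-hydroxy-2,2-diphenyl-1,3-benzodioxole-5-carbaldehyde | O=Cc1cc2OC(c3ccccc3)(c3ccccc3)Oc2cc1O | intermediate
7 | succinic anhydride | O=C1CCC(=O)O1 | starting material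
8 | 4-[(6-formyl-2,2-diphenyl-1,3-benzodioxol-5-yl)oxy]-4-oxobutanoic acid | OC(=O)CCC(=O)Oc1cc2OC(c3ccccc3)(c3ccccc3)Oc2cc1C=O | intermediate
9 | 6-formyl-2,2-diphenyl-1,3-benzodioxol-5-yl 4-chloro-4-oxobutanoate | ClC(=O)CCC(=O)Oc1cc2OC(c3ccccc3)(c3ccccc3)Oc2cc1C=O | intermediate
10 | 1-(6-formyl-2,2-diphenyl-1,3-benzodioxol-5-yl) 4-[6-formyl-2,4-dimethoxy-3-(methoxymethoxy)phenyl] butanedioate | COCOc1c(OC)cc(C=O)c(OC(=O)CCC(=O)Oc2cc3OC(c4ccccc4)(c4ccccc4)Oc3cc2C=O)c1OC | intermediate
11 | 6-formyl-2,4-dimethoxy-3-(methoxymethoxy)phenyl 2-(6-oxo-2,2-diphenyl-6H-[1,3]dioxolo[4,5-g]chromen-7-yl)acetate | COCOc1c(OC)cc(C=O)c(OC(=O)Cc2cc3cc4OC(c5ccccc5)(c5ccccc5)Oc4cc3oc2=O)c1OC | intermediate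
12 | 7-[6,8-dimethoxy-7-(methoxymethoxy)-2-oxo-2H-chromen-3-yl]-2,2-diphenyl-6H-[1,3]dioxolo[4,5-g]chromen-6-one | COCOc1c(OC)cc2cc(-c3cc4cc5OC(c6ccccc6)(c6ccccc6)Oc5cc4oc3=O)c(=O)oc2c1OC | intermediate
13 | arteminorin C | COc1cc2cc(-c3cc4cc(O)c(O)cc4oc3=O)c(=O)oc2c(OC)c1O | target

## Step count and risk

Total step count: 8. Longest linear sequence: 6 steps (steps 1, 2, 3, 6, 7, 8).

**Step 7 (key step).** The first, unactivated succinate methylene may enolise so slowly that nucleophilic acyl transfer by the amidine base, or by the water that the condensation releases, outpaces ring closure. Exchange of aryloxy groups between molecules would then erase the unsymmetrical pairing. The fallback sets out from 8 and comes back at 12. Acid 8 is heated with Et3N and additional 7, with no second aryl group present and so no crossover possible, in a Perkin condensation that closes ring C alone and gives 2-(6-oxo-2,2-diphenyl-6H-[1,3]dioxolo[4,5-g]chromen-7-yl)acetic acid F1. Carbodiimide esterification of F1 with 4 (EDC·HCl, DMAP cat., CH2Cl2) then gives 11, this time made on purpose. Its arylacetate-type methylene should close ring B with Et3N or a little DBU at room temperature to give 12.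

**Step 2.** Protodebromination, slow substitution at the doubly ortho-substituted carbon, or base-induced degradation of the electron-rich aldehyde at reflux may prevail over hydroxylation. The fallback sets out from 2 and comes back at 4, so that step 3 is no longer needed. Phenol 2 is first capped (MOMCl, K2CO3, acetone) to give 2-bromo-3,5-dimethoxy-4-(methoxymethoxy)benzaldehyde F2. Miyaura borylation (B2pin2, Pd(dppf)Cl2, KOAc, dioxane, 90 °C) gives 3,5-dimethoxy-4-(methoxymethoxy)-2-(4,4,5,5-tetramethyl-1,3,2-dioxaborolan-2-yl)benzaldehyde F3. Oxidation of the C–B bond with trimethylamine N-oxide, which does not trigger a Dakin oxidation of the aldehyde, gives 4.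

**Step 6.** Acylation of the hindered, hydrogen-bonded hydroxyl of 4 may be slow enough for ketene formation from 9 or acyl transfer between aryl esters to compete. The fallback reverses the roles of the two phenols; it sets out from 4, 7 and 6 and comes back at 10. The hindered phenol 4 opens the small anhydride 7 (Et3N, DMAP) to give 4-[6-formyl-2,4-dimethoxy-3-(methoxymethoxy)phenoxy]-4-oxobutanoic acid F4. The neutral chlorinating agent 1-chloro-N,N,2-trimethylprop-1-en-1-amine, which spares the methoxymethyl ether, converts F4 into 6-formyl-2,4-dimethoxy-3-(methoxymethoxy)phenyl 4-chloro-4-oxobutanoate F5. The less hindered phenol 6 with pyridine then gives 10.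

**Step 8.** Electrophilic hydroxymethylation of the freed, electron-rich ring D by the formaldehyde unit of the methoxymethyl group may occur, or ketal hydrolysis may stay incomplete under conditions mild enough for the rest of the molecule. The fallback stages the unmasking; it sets out from 12 and comes back at 13. Dilute HCl in MeOH/THF at room temperature removes only the methoxymethyl ether and gives 7-(7-hydroxy-6,8-dimethoxy-2-oxo-2H-chromen-3-yl)-2,2-diphenyl-6H-[1,3]dioxolo[4,5-g]chromen-6-one F6. At this stage ring D is still an ether, and ring A has no free position ortho or para to its hydroxyl. After removal of the volatiles, the ketal is cleaved separately in AcOH/H2O (4:1) at reflux to give 13.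

## Further compounds

F1 | step 7 | 2-(6-oxo-2,2-diphenyl-6H-[1,3]dioxolo[4,5-g]chromen-7-yl)acetic acid | OC(=O)Cc1cc2cc3OC(c4ccccc4)(c4ccccc4)Oc3cc2oc1=O
F2 | step 2 | 2-bromo-3,5-dimethoxy-4-(methoxymethoxy)benzaldehyde | COCOc1c(OC)cc(C=O)c(Br)c1OC
F3 | step 2 | 3,5-dimethoxy-4-(methoxymethoxy)-2-(4,4,5,5-tetramethyl-1,3,2-dioxaborolan-2-yl)benzaldehyde | COCOc1c(OC)cc(C=O)c(B2OC(C)(C)C(C)(C)O2)c1OC
F4 | step 6 | 4-[6-formyl-2,4-dimethoxy-3-(methoxymethoxy)phenoxy]-4-oxobutanoic acid | COCOc1c(OC)cc(C=O)c(OC(=O)CCC(=O)O)c1OC
F5 | step 6 | 6-formyl-2,4-dimethoxy-3-(methoxymethoxy)phenyl 4-chloro-4-oxobutanoate | COCOc1c(OC)cc(C=O)c(OC(=O)CCC(=O)Cl)c1OC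
F6 | step 8 | 7-(7-hydroxy-6,8-dimethoxy-2-oxo-2H-chromen-3-yl)-2,2-diphenyl-6H-[1,3]dioxolo[4,5-g]chromen-6-one | COc1cc2cc(-c3cc4cc5OC(c6ccccc6)(c6ccccc6)Oc5cc4oc3=O)c(=O)oc2c(OC)c1O
A1 | alternative 1 | 3-bromo-6,8-dimethoxy-7-(methoxymethoxy)-2H-chromen-2-one | COCOc1c(OC)cc2cc(Br)c(=O)oc2c1OC
A2 | alternative 1 | 2,2-diphenyl-7-(4,4,5,5-tetramethyl-1,3,2-dioxaborolan-2-yl)-6H-[1,3]dioxolo[4,5-g]chromen-6-one | CC1(C)OB(OC1(C)C)c1cc2cc3OC(c4ccccc4)(c4ccccc4)Oc3cc2oc1=O
A3 | alternative 2 | dimethyl (2E,3E)-2-{[2-hydroxy-3,5-dimethoxy-4-(methoxymethoxy)phenyl]methylidene}-3-[(6-hydroxy-2,2-diphenyl-1,3-benzodioxol-5-yl)methylidene]butanedioate | COCOc1c(OC)cc(/C=C(C(=O)OC)\C(C(=O)OC)=C/c2cc3OC(c4ccccc4)(c4ccccc4)Oc3cc2O)c(O)c1OC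
A4 | alternative 3 | 6-[(1E,3E)-4-[2-hydroxy-3,5-dimethoxy-4-(methoxymethoxy)phenyl]buta-1,3-dien-1-yl]-2,2-diphenyl-1,3-benzodioxol-5-ol | COCOc1c(OC)cc(/C=C/C=C/c2cc3OC(c4ccccc4)(c4ccccc4)Oc3cc2O)c(O)c1OC
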